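The oxolane is cut into formaldehyde (C5–O1) and a C2–C3–C4 unit stored as a lactone-fused donor–acceptor cyclopropane. The key step exploits the 4-hydroxyl of the guaiacyl ring on C2, para to that benzylic carbon: freed as phenoxide, it opens the cyclopropane to a para-quinone methide enolate that takes up formaldehyde at C4 (C4–C5) and closes by oxa-1,6-addition at C2 (O1–C2), as in lignan biosynthesis. The precursor, a silyl-protected 6-aryl-3-oxabicyclo[3.1.0]hexanone ester, carries one organocatalytically set centre (C3) that relays C2 and C4. Its lactone later becomes the acylated CH2O on C3 and the benzylic CH2 on C4; the activating ester is removed.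

Key step: step 4

Assumption: (2R)-2-methylbutanoic acid and (R)-2-[diphenyl(trimethylsilyloxy)methyl]pyrrolidine are bought as single enantiomers; formaldehyde is generated from paraformaldehyde.

**Step 1**
Reactants: 1 (2E)-3-(4-hydroxy-3-methoxyphenyl)prop-2-enal (coniferaldehyde)
Product: 2 (2E)-3-{4-[(tert-butyldimethylsilyl)oxy]-3-methoxyphenyl}prop-2-enal
Conditions: TBSCl, imidazole, DMF, rt
Reagents that add atoms: tert-butyldimethylsilyl chloride, CC(C)(C)[Si](C)(C)Cl
Why: Silyl ether formation on the phenol, which masks the phenoxide that later triggers the key step.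

**Step 2**
Reactants: 2 (2E)-3-{4-[(tert-butyldimethylsilyl)oxy]-3-methoxyphenyl}prop-2-enal; 3 dimethyl bromomalonate
Product: 4 dimethyl (2S,3R)-2-formyl-3-{4-[(tert-butyldimethylsilyl)oxy]-3-methoxyphenyl}cyclopropane-1,1-dicarboxylate
Conditions: (R)-2-[diphenyl(trimethylsilyloxy)methyl]pyrrolidine (20 mol%), 2,6-lutidine (1.1 equiv), CH2Cl2, 0 °C
Reagents that add atoms: none
Why: Organocatalytic Michael-initiated ring closure, in which the diphenyl(silyloxy)methyl arm of the (R)-catalyst shields one face of the E-iminium ion so that the bromomalonate adds to the Re face of the β-carbon and the enamine then closes by 3-exo-tet alkylation trans to the aryl group, fixing C2 as S (C3 of the target).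

**Step 3**
Reactants: 4 dimethyl (2S,3R)-2-formyl-3-{4-[(tert-butyldimethylsilyl)oxy]-3-methoxyphenyl}cyclopropane-1,1-dicarboxylate
Product: 6 methyl (1R,5S,6R)-6-{4-[(tert-butyldimethylsilyl)oxy]-3-methoxyphenyl}-2-oxo-3-oxabicyclo[3.1.0]hexane-1-carboxylate, via hydroxymethyl diester 5 (not isolated)
Conditions: NaBH4, MeOH, 0 °C; then PPTS (cat.), CH2Cl2, rt
Reagents that add atoms: none
Why: Borohydride reduction of the aldehyde followed by lactonisation of the new alcohol onto the only ester cis to it, which ties the C3 CH2O to the future C4 carbonyl carbon and leaves one activating ester.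

**Step 4**
Reactants: 6 methyl (1R,5S,6R)-6-{4-[(tert-butyldimethylsilyl)oxy]-3-methoxyphenyl}-2-oxo-3-oxabicyclo[3.1.0]hexane-1-carboxylate; 7 formaldehyde
Product: 10 methyl (1S,5S,6R)-6-[4-(benzyloxy)-3-methoxyphenyl]-2-oxo-3,7-dioxabicyclo[3.3.0]octane-1-carboxylate, via quinone methide enolate 8 (not isolated), via annulated caesium phenoxide 9 (not isolated)
Conditions: CsF (2.2 equiv), CH2O (3 equiv, THF solution from cracked paraformaldehyde), DMF, −20 °C → rt; then BnBr (1.5 equiv), rt
Reagents that add atoms: benzyl bromide, BrCc1ccccc1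
Why: Proposed new method: fluoride unmasks the phenoxide of the C6 aryl ring, whose para push heterolyses the strained, doubly acceptor-activated C1–C6 bond to the para-quinone methide enolate 8, and this carbanion hydroxymethylates on formaldehyde (C–C bond) to an alkoxide that adds 1,6 to the quinone methide (O–C bond) and restores the arene as phenoxide 9, which is then benzylated. The closest known reaction types are the fluoride- or base-triggered opening of 4-siloxy- or 4-hydroxyaryl cyclopropane-1,1-diesters to para-quinone methides that take up external nucleophiles by 1,6-addition and the Lewis-acid (3+2) annulation of donor–acceptor cyclopropanes with aldehydes; the anionic course is preferred here because formaldehyde is a first-rate carbon electrophile but a poor oxygen nucleophile, and because the SN2-type Lewis-acid course would invert C6 of this trans cyclopropane and give the wrong C6 epimer. The oxolane closes in a 5-exo-trig oxa-1,6-addition, the laboratory copy of the hydroxyl-to-quinone-methide closure that forms the furofuran lignans in nature. C1 (C4 of the target) is controlled by the lactone, since only the hydroxymethyl adduct cis to the side chain can close to the cis-fused bicycle and the other returns by retro-aldol. C6 (C2 of the target) is set in the closure by C5: A(1,3) strain keeps H5 in the plane of the quinone methide, so the alkoxide delivered from C1 meets the face that places the aryl group exo, trans to the lactone CH2O, whichever configuration C6 had in 6. The step needs C-attack on formaldehyde and cyclisation to outrun intermolecular 1,6-addition of one enolate to another quinone methide, which excess monomeric formaldehyde, dilution and the intramolecular closure should secure.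

**Step 5**
Reactants: 10 methyl (1S,5S,6R)-6-[4-(benzyloxy)-3-methoxyphenyl]-2-oxo-3,7-dioxabicyclo[3.3.0]octane-1-carboxylate
Product: 11 (1S,5S,6R)-6-[4-(benzyloxy)-3-methoxyphenyl]-3,7-dioxabicyclo[3.3.0]octan-2-one
Conditions: LiCl (3 equiv), H2O (2 equiv), DMSO, 140 °C
Reagents that add atoms: none
Why: Krapcho dealkoxycarbonylation removes the activating ester, and protonation of the lactone enolate can only give the cis-fused bicycle, so C1 (C4 of the target) stays cis to the C5 CH2O.

**Step 6**
Reactants: 11 (1S,5S,6R)-6-[4-(benzyloxy)-3-methoxyphenyl]-3,7-dioxabicyclo[3.3.0]octan-2-one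
Product: 12 (1S,5S,6R)-6-[4-(benzyloxy)-3-methoxyphenyl]-3,7-dioxabicyclo[3.3.0]octan-2-ol (lactol, both anomers)
Conditions: i-Bu2AlH (1.1 equiv), CH2Cl2, −78 °C
Reagents that add atoms: none
Why: Partial reduction of the γ-lactone, which stops at the aluminium hemiacetal at low temperature and touches no ring stereocentre.

**Step 7**
Reactants: 12 (1S,5S,6R)-6-[4-(benzyloxy)-3-methoxyphenyl]-3,7-dioxabicyclo[3.3.0]octan-2-ol; 13 1-(benzyloxy)-4-bromo-2-methoxybenzene
Product: 15 {(2R,3S,4S)-2-[4-(benzyloxy)-3-methoxyphenyl]-4-{[4-(benzyloxy)-3-methoxyphenyl](hydroxy)methyl}oxolan-3-yl}methanol (carbinol epimers), via aryl Grignard reagent 14 (not isolated)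
Conditions: 13, Mg, THF, rt; then 12, THF, 0 °C → rt (3 equiv of 14)
Reagents that add atoms: none
Why: Grignard addition to the open hydroxy aldehyde form of the lactol frees the C3 CH2OH and brings in the second aryl group, and the new carbinol centre, formed without control, is removed in step 9.

**Step 8**
Reactants: 15 {(2R,3S,4S)-2-[4-(benzyloxy)-3-methoxyphenyl]-4-{[4-(benzyloxy)-3-methoxyphenyl](hydroxy)methyl}oxolan-3-yl}methanol; 16 (2R)-2-methylbutanoic acid
Product: 17 {(2R,3S,4S)-2-[4-(benzyloxy)-3-methoxyphenyl]-4-{[4-(benzyloxy)-3-methoxyphenyl](hydroxy)methyl}oxolan-3-yl}methyl (2R)-2-methylbutanoate (carbinol epimers)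
Conditions: EDC·HCl (1.2 equiv), DMAP (0.1 equiv), CH2Cl2, 0 °C
Reagents that add atoms: none
Why: Steglich-type esterification, selective for the primary hydroxyl over the hindered secondary benzylic one, which also blocks the hydroxyl that would otherwise close a furofuran in step 9 and should not enolise the (R) centre of the acid.

**Step 9**
Reactants: 17 {(2R,3S,4S)-2-[4-(benzyloxy)-3-methoxyphenyl]-4-{[4-(benzyloxy)-3-methoxyphenyl](hydroxy)methyl}oxolan-3-yl}methyl (2R)-2-methylbutanoate
Product: 18 {(2R,3S,4S)-2-[4-(benzyloxy)-3-methoxyphenyl]-4-[4-(benzyloxy)-3-methoxybenzyl]oxolan-3-yl}methyl (2R)-2-methylbutanoate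
Conditions: Et3SiH (5 equiv), BF3·OEt2 (2 equiv), CH2Cl2, −78 → −40 °C
Reagents that add atoms: none
Why: Ionic hydrogenation, in which the secondary benzylic alcohol ionises to a 4-alkoxybenzyl cation that Et3SiH reduces to CH2 at a temperature at which the cyclic benzylic ether C2–O1 should not ionise.

**Step 10**
Reactants: 18 {(2R,3S,4S)-2-[4-(benzyloxy)-3-methoxyphenyl]-4-[4-(benzyloxy)-3-methoxybenzyl]oxolan-3-yl}methyl (2R)-2-methylbutanoate
Product: 19 [(2R,3S,4S)-2-(4-hydroxy-3-methoxyphenyl)-4-(4-hydroxy-3-methoxybenzyl)oxolan-3-yl]methyl (2R)-2-methylbutanoate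
Conditions: H2 (1 atm), Pd/C (10%), EtOAc, rt
Reagents that add atoms: none
Why: Hydrogenolysis of the two aryl benzyl ethers, which should be cleaved much faster than the dialkyl benzylic ether C2–O1, with the ester and all stereocentres untouched.

**Compound list**

1 | (2E)-3-(4-hydroxy-3-methoxyphenyl)prop-2-enal (coniferaldehyde) | O=C/C=C/c1ccc(O)c(OC)c1 | starting material
2 | (2E)-3-{4-[(tert-butyldimethylsilyl)oxy]-3-methoxyphenyl}prop-2-enal | O=C/C=C/c1ccc(O[Si](C)(C)C(C)(C)C)c(OC)c1 | intermediate
3 | dimethyl bromomalonate | COC(=O)C(Br)C(=O)OC | starting material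
4 | dimethyl (2S,3R)-2-formyl-3-{4-[(tert-butyldimethylsilyl)oxy]-3-methoxyphenyl}cyclopropane-1,1-dicarboxylate | COC(=O)C1(C(=O)OC)[C@@H](C=O)[C@@H]1c1ccc(O[Si](C)(C)C(C)(C)C)c(OC)c1 | intermediate
5 | dimethyl (2S,3R)-2-(hydroxymethyl)-3-{4-[(tert-butyldimethylsilyl)oxy]-3-methoxyphenyl}cyclopropane-1,1-dicarboxylate | COC(=O)C1(C(=O)OC)[C@@H](CO)[C@@H]1c1ccc(O[Si](C)(C)C(C)(C)C)c(OC)c1 | intermediate (not isolated)
6 | methyl (1R,5S,6R)-6-{4-[(tert-butyldimethylsilyl)oxy]-3-methoxyphenyl}-2-oxo-3-oxabicyclo[3.1.0]hexane-1-carboxylate | COC(=O)[C@]12C(=O)OC[C@H]1[C@@H]2c1ccc(O[Si](C)(C)C(C)(C)C)c(OC)c1 | intermediate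
7 | formaldehyde | C=O | starting material
8 | caesium (4S)-3-(methoxycarbonyl)-4-[(3-methoxy-4-oxocyclohexa-2,5-dien-1-ylidene)methyl]-4,5-dihydrofuran-2-olate | COC(=O)C1=C([O-])OC[C@H]1C=C1C=CC(=O)C(OC)=C1.[Cs+] | intermediate (not isolated)
9 | caesium 2-methoxy-4-[(1S,5S,6R)-1-(methoxycarbonyl)-2-oxo-3,7-dioxabicyclo[3.3.0]octan-6-yl]phenolate | COC(=O)[C@@]12CO[C@@H](c3ccc([O-])c(OC)c3)[C@@H]1COC2=O.[Cs+] | intermediate (not isolated)
10 | methyl (1S,5S,6R)-6-[4-(benzyloxy)-3-methoxyphenyl]-2-oxo-3,7-dioxabicyclo[3.3.0]octane-1-carboxylate | COC(=O)[C@@]12CO[C@@H](c3ccc(OCc4ccccc4)c(OC)c3)[C@@H]1COC2=O | intermediate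
11 | (1S,5S,6R)-6-[4-(benzyloxy)-3-methoxyphenyl]-3,7-dioxabicyclo[3.3.0]octan-2-one | O=C1OC[C@@H]2[C@H]1CO[C@H]2c1ccc(OCc2ccccc2)c(OC)c1 | intermediate
12 | (1S,5S,6R)-6-[4-(benzyloxy)-3-methoxyphenyl]-3,7-dioxabicyclo[3.3.0]octan-2-ol (both anomers) | OC1OC[C@@H]2[C@H]1CO[C@H]2c1ccc(OCc2ccccc2)c(OC)c1 | intermediate
13 | 1-(benzyloxy)-4-bromo-2-methoxybenzene | COc1cc(Br)ccc1OCc1ccccc1 | starting material
14 | [4-(benzyloxy)-3-methoxyphenyl]magnesium bromide | COc1cc([Mg]Br)ccc1OCc1ccccc1 | intermediate (not isolated)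
15 | {(2R,3S,4S)-2-[4-(benzyloxy)-3-methoxyphenyl]-4-{[4-(benzyloxy)-3-methoxyphenyl](hydroxy)methyl}oxolan-3-yl}methanol (carbinol epimers) | OC[C@@H]1[C@H](C(O)c2ccc(OCc3ccccc3)c(OC)c2)CO[C@H]1c1ccc(OCc2ccccc2)c(OC)c1 | intermediate
16 | (2R)-2-methylbutanoic acid | CC[C@@H](C)C(=O)O | starting material
17 | {(2R,3S,4S)-2-[4-(benzyloxy)-3-methoxyphenyl]-4-{[4-(benzyloxy)-3-methoxyphenyl](hydroxy)methyl}oxolan-3-yl}methyl (2R)-2-methylbutanoate (carbinol epimers) | CC[C@@H](C)C(=O)OC[C@@H]1[C@H](C(O)c2ccc(OCc3ccccc3)c(OC)c2)CO[C@H]1c1ccc(OCc2ccccc2)c(OC)c1 | intermediate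
18 | {(2R,3S,4S)-2-[4-(benzyloxy)-3-methoxyphenyl]-4-[4-(benzyloxy)-3-methoxybenzyl]oxolan-3-yl}methyl (2R)-2-methylbutanoate | CC[C@@H](C)C(=O)OC[C@@H]1[C@H](Cc2ccc(OCc3ccccc3)c(OC)c2)CO[C@H]1c1ccc(OCc2ccccc2)c(OC)c1 | intermediate
19 | [(2R,3S,4S)-2-(4-hydroxy-3-methoxyphenyl)-4-(4-hydroxy-3-methoxybenzyl)oxolan-3-yl]methyl (2R)-2-methylbutanoate | CC[C@@H](C)C(=O)OC[C@@H]1[C@H](Cc2ccc(O)c(OC)c2)CO[C@H]1c1ccc(O)c(OC)c1 | target

Total step count: 10. Longest linear sequence: 10 steps (1 → 19); 3, 7, 13 and 16 are bought.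

**Steps most likely to fail**

Step 4. The quinone methide enolate may add to a second quinone methide and oligomerise, or the closure may lose face selectivity at C6. The fallback is known chemistry, the iodide-relay form of the cyclopropane/carbonyl annulation (ring-opening aldol), and sets out from 6. With MgI2 (1.2 equiv) and formaldehyde in THF at rt to 50 °C, iodide should open the C1–C6 bond with inversion to a benzylic iodide and a magnesium enolate. The enolate adds to formaldehyde and the alkoxide displaces the labile benzylic iodide, by a second inversion or through the ion pair under the same A(1,3) control. This should give the exo adduct methyl (1S,5S,6R)-6-{4-[(tert-butyldimethylsilyl)oxy]-3-methoxyphenyl}-2-oxo-3,7-dioxabicyclo[3.3.0]octane-1-carboxylate F1. CsF and BnBr in DMF then exchange the silyl ether for the benzyl ether, and the route is rejoined at 10.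

Step 9. The Lewis acid may also ionise the ring benzylic ether C2–O1 (epimerisation at C2 or reductive ring opening), or the benzylic cation may lose H4 and scramble C4. The fallback avoids cations by a Barton–McCombie deoxygenation and sets out from 17. PhOC(=S)Cl, pyridine and DMAP in CH2Cl2 give {(2R,3S,4S)-2-[4-(benzyloxy)-3-methoxyphenyl]-4-{[4-(benzyloxy)-3-methoxyphenyl][(phenoxycarbonothioyl)oxy]methyl}oxolan-3-yl}methyl (2R)-2-methylbutanoate F2. Bu3SnH and AIBN in toluene at 80 °C then reduce the benzylic radical to CH2, and the route is rejoined at 18.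

Step 10. Hydrogenolysis may go on to cleave the ring benzylic bond C2–O1 once the benzyl ethers are gone. The fallback replaces hydrogenolysis by Lewis-acid debenzylation with a cation scavenger and sets out from 18. BCl3 (4 equiv) and pentamethylbenzene (6 equiv) in CH2Cl2 at −78 °C should remove both benzyl groups and give 19 directly, with no new intermediate.

**Further compounds**

F1 | step 4 | methyl (1S,5S,6R)-6-{4-[(tert-butyldimethylsilyl)oxy]-3-methoxyphenyl}-2-oxo-3,7-dioxabicyclo[3.3.0]octane-1-carboxylate | COC(=O)[C@@]12CO[C@@H](c3ccc(O[Si](C)(C)C(C)(C)C)c(OC)c3)[C@@H]1COC2=O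
F2 | step 9 | {(2R,3S,4S)-2-[4-(benzyloxy)-3-methoxyphenyl]-4-{[4-(benzyloxy)-3-methoxyphenyl][(phenoxycarbonothioyl)oxy]methyl}oxolan-3-yl}methyl (2R)-2-methylbutanoate | CC[C@@H](C)C(=O)OC[C@@H]1[C@H](C(OC(=S)Oc2ccccc2)c2ccc(OCc3ccccc3)c(OC)c2)CO[C@H]1c1ccc(OCc2ccccc2)c(OC)c1
F0 | step 10 | none | none
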